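**Retrosynthetic overview**

1. Locants: hydrindane C1–C7a (ring A = cyclopentane C1/C2/C3/C3a/C7a, ring B = cyclohexane C3a/C4/C5/C6/C7/C7a); C8 = the C(=CH2) carbon; C9 = CH(CH2OAc); lactone C10 (CH), C11 (CH2CO), C12 (CH2O).
2. Late stage: C8=CH2 from a C8 ketone; C1–C8 by acyl Stille coupling of a ring-A alkenylstannane with an acid chloride made from (S)-paraconic acid, whose lactone is transposed into the target lactone by reduction and relactonisation at the end.
3. Ring A is closed by aldol condensation (C2–C3) of a 1,4-keto aldehyde; ring B is made before it, in the key step, by a hydrogen-atom-transfer radical–polar crossover annulation that forms C3a–C4 and C7–C7a from an acyclic enone and 4-methylpent-4-enal.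
4. Enabling feature: in ring B the gem-dimethyl carbon C4 flanks C3a and the methylene C7 flanks the methyl-bearing quaternary C7a. C4 can therefore be a tertiary radical (from an isopropenyl group), C3a/C7a the β/α carbons of an enone whose carbonyl is C1, and C7 an aldehyde carbon whose oxygen is removed later. One bought stereocentre (the dioxolane carbon, future C3) relays to C3a and C7a in that event.
5. Ring order: ring B (step 3), ring A (step 6), final γ-lactone (step 15).

Key step: step 3

Assumption: the tertiary radical is taken to attack enone 5 anti to the dioxolane CH2 group (on the face of the ring oxygen) in the allylic-strain-minimised conformer, which fixes (S)-aldehyde 3 as the input; 3, ylide 4 and (S)-paraconic acid 16 are taken as catalogue compounds.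

**Route**

Step 1
Reactants: 1 4-methylpent-4-en-1-ol
Product: 2 4-methylpent-4-enal
Conditions: PhI(OAc)2 (1.1 equiv), TEMPO (10 mol %), CH2Cl2, rt; used as a distilled solution
Reagents that add atoms: none
Why: Oxoammonium (TEMPO) oxidation of a primary alcohol should stop at the aldehyde and leave the 1,1-disubstituted alkene untouched.

Step 2
Reactants: 3 (4S)-2,2-dimethyl-1,3-dioxolane-4-carbaldehyde; 4 3-(triphenyl-λ5-phosphanylidene)butan-2-one
Product: 5 (3E)-4-[(4R)-2,2-dimethyl-1,3-dioxolan-4-yl]-3-methylbut-3-en-2-one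
Conditions: CH2Cl2, 40 °C
Reagents that add atoms: none
Why: Wittig olefination with a stabilised, α-branched ylide is base-free (no epimerisation of the α-alkoxy aldehyde) and should be E-selective.

Step 3
Reactants: 5 (3E)-4-[(4R)-2,2-dimethyl-1,3-dioxolan-4-yl]-3-methylbut-3-en-2-one; 2 4-methylpent-4-enal (3 equiv)
Product: 7 1-[(1R,2S,6S)-2-[(4R)-2,2-dimethyl-1,3-dioxolan-4-yl]-6-hydroxy-1,3,3-trimethylcyclohexyl]ethan-1-one, via iron enolate 6 (not isolated)
Conditions: Fe(acac)3 (20 mol %), PhSiH3 (2.5 equiv), EtOH (4 equiv), ClCH2CH2Cl, 0 °C → rt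
Reagents that add atoms: none
Why: Hydrogen-atom transfer from an iron hydride (from Fe(acac)3 and PhSiH3) to the isopropenyl group of 2 should give the tertiary C4 radical, which adds to the β-carbon C3a of enone 5 (C3a–C4); the α-keto radical is reduced by divalent iron to the trivalent-iron enolate 6, located only at C7a, which closes on the tethered aldehyde C7 (C7–C7a), and alcoholysis turns the catalyst over. The closest known reaction type is the hydrogen-atom-transfer-initiated radical–polar crossover annulation (Giese addition then intramolecular aldol) of γ,δ-unsaturated aldehydes with α,β-unsaturated carbonyl compounds, used here with an acyclic α-methyl enone. Ring B is closed in a 6-(enolexo)-exo-trig aldol through a chair transition state. C3a is set by 1,2-induction from the dioxolane carbon: 1,3-allylic strain with the C7a methyl holds its C–H in the alkene plane and the bulky radical enters anti to the dioxolane CH2; C7a is then set by C3a, because in 6 the C3a–H eclipses the enolate double bond and the aldehyde tethered through C4 reaches the face that puts the 7a-methyl axial and anti to 3a-H, with acetyl and dioxolanyl trans-diequatorial (the arrangement a trans-hydrindane needs); the C7 carbinol (expected axial from a chelated transition state) is removed in step 4. The step needs hydrogen-atom transfer to the electron-rich 1,1-disubstituted alkene and not to the enone (secured by the electron-poor, trisubstituted alkene of 5), ring closure faster than protonation of 6 (secured by the six-membered chelated transition state and the small amount of alcohol), and an acyclic enolate, since a cyclopentenone acceptor would force a cis ring fusion.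

Step 4
Reactants: 7 1-[(1R,2S,6S)-2-[(4R)-2,2-dimethyl-1,3-dioxolan-4-yl]-6-hydroxy-1,3,3-trimethylcyclohexyl]ethan-1-one
Product: 8 1-[(1S,6S)-6-[(4R)-2,2-dimethyl-1,3-dioxolan-4-yl]-1,5,5-trimethylcyclohex-2-en-1-yl]ethan-1-one
Conditions: Burgess reagent (2 equiv), PhMe, 70 °C
Reagents that add atoms: none
Why: Burgess syn-elimination is non-basic (no retro-aldol) and regiospecific, because C7a is quaternary and only C6 carries β-hydrogens.

Step 5
Reactants: 8 1-[(1S,6S)-6-[(4R)-2,2-dimethyl-1,3-dioxolan-4-yl]-1,5,5-trimethylcyclohex-2-en-1-yl]ethan-1-one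
Product: 10 (1S,2S)-2-acetyl-2,6,6-trimethylcyclohex-3-ene-1-carbaldehyde, via vicinal diol 9 (not isolated)
Conditions: H5IO6 (1.5 equiv), EtOAc, rt
Reagents that add atoms: none
Why: Periodic acid should hydrolyse the terminal acetonide and cleave the glycol in one pot, turning the stereocentre that directed step 3 into the C3 aldehyde under acidic, non-enolising conditions that leave C3a (flanked by two quaternary carbons) intact.

Step 6
Reactants: 10 (1S,2S)-2-acetyl-2,6,6-trimethylcyclohex-3-ene-1-carbaldehyde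
Product: 11 (3aS,7aS)-4,4,7a-trimethyl-3a,4,5,7a-tetrahydro-1H-inden-1-one
Conditions: KOH (2% in MeOH), 0 °C → rt, short reaction time
Reagents that add atoms: none
Why: Intramolecular aldol condensation of a 1,4-keto aldehyde (the classical cyclopentenone synthesis) closes ring A between C2 and C3; the ketone can enolise only at its methyl group, and the trans ring fusion is carried over from 10.

Step 7
Reactants: 11 (3aS,7aS)-4,4,7a-trimethyl-3a,4,5,7a-tetrahydro-1H-inden-1-one
Product: 12 (3aS,7aS)-4,4,7a-trimethyloctahydro-1H-inden-1-one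
Conditions: H2 (1 atm), Pd/C (10%), EtOAc, rt
Reagents that add atoms: none
Why: Heterogeneous hydrogenation should saturate both disubstituted alkenes without creating a stereocentre, and removes the γ-acidic enone.

Step 8
Reactants: 12 (3aS,7aS)-4,4,7a-trimethyloctahydro-1H-inden-1-one
Product: 14 (3aS,7aS)-4,4,7a-trimethyl-3a,4,5,6,7,7a-hexahydro-3H-inden-1-yl trifluoromethanesulfonate, via potassium enolate 13 (not isolated)
Conditions: KN(SiMe3)2, THF, −78 °C; then PhNTf2, −78 → 0 °C
Reagents that add atoms: N-phenylbis(trifluoromethanesulfonimide), O=S(=O)(N(c1ccccc1)S(=O)(=O)C(F)(F)F)C(F)(F)F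
Why: The ketone has α-hydrogens only at C2, so enolate O-triflation should give the C1=C2 enol triflate regiospecifically.

Step 9
Reactants: 14 (3aS,7aS)-4,4,7a-trimethyl-3a,4,5,6,7,7a-hexahydro-3H-inden-1-yl trifluoromethanesulfonate
Product: 15 trimethyl[(3aS,7aS)-4,4,7a-trimethyl-3a,4,5,6,7,7a-hexahydro-3H-inden-1-yl]stannane
Conditions: Me3SnSnMe3, Pd(PPh3)4 (5 mol %), LiCl (5 equiv), THF, 65 °C
Reagents that add atoms: hexamethylditin, C[Sn](C)(C)[Sn](C)(C)C
Why: Zerovalent-palladium-catalysed stannylation of an enol triflate with a distannane is a standard entry to cycloalkenylstannanes.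

Step 10
Reactants: 16 (3S)-5-oxooxolane-3-carboxylic acid [(S)-paraconic acid]; 17 benzyl bromoacetate
Product: 19 (3S,4S)-4-[2-(benzyloxy)-2-oxoethyl]-5-oxooxolane-3-carboxylic acid, via dilithium enolate carboxylate 18 (not isolated)
Conditions: LiN(SiMe3)2 (2.2 equiv), THF, −78 °C; then 17, −78 → −40 °C; 1 M HCl work-up
Reagents that add atoms: none
Why: In the dianion the carboxylate blocks deprotonation at C9, and the lactone enolate should be alkylated anti to the adjacent carboxylate, which sets C10 trans to C9 (substrate-controlled enolate alkylation).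

Step 11
Reactants: 19 (3S,4S)-4-[2-(benzyloxy)-2-oxoethyl]-5-oxooxolane-3-carboxylic acid
Product: 20 benzyl 2-[(3S,4S)-4-(carbonochloridoyl)-2-oxooxolan-3-yl]acetate
Conditions: (COCl)2 (1.5 equiv), DMF (cat.), CH2Cl2, 0 °C → rt; concentrated and used crude
Reagents that add atoms: oxalyl chloride, ClC(=O)C(Cl)=O
Why: Acid chloride formation with oxalyl chloride and catalytic DMF is base-free, so C9 is not epimerised.

Step 12
Reactants: 15 trimethyl[(3aS,7aS)-4,4,7a-trimethyl-3a,4,5,6,7,7a-hexahydro-3H-inden-1-yl]stannane; 20 benzyl 2-[(3S,4S)-4-(carbonochloridoyl)-2-oxooxolan-3-yl]acetate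
Product: 21 benzyl 2-[(3S,4S)-2-oxo-4-{[(3aS,7aS)-4,4,7a-trimethyl-3a,4,5,6,7,7a-hexahydro-3H-inden-1-yl]carbonyl}oxolan-3-yl]acetate
Conditions: Pd2(dba)3 (2.5 mol %), tri(2-furyl)phosphine (10 mol %), THF, 50 °C
Reagents that add atoms: none
Why: Acyl Stille coupling of an acid chloride with an alkenylstannane forms C1–C8 under neutral conditions; the C9 configuration is also that of the more stable trans-disubstituted lactone.

Step 13
Reactants: 21 benzyl 2-[(3S,4S)-2-oxo-4-{[(3aS,7aS)-4,4,7a-trimethyl-3a,4,5,6,7,7a-hexahydro-3H-inden-1-yl]carbonyl}oxolan-3-yl]acetate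
Product: 22 2-[(3S,4S)-2-oxo-4-{[(1S,3aS,7aS)-4,4,7a-trimethyloctahydro-1H-inden-1-yl]carbonyl}oxolan-3-yl]acetic acid
Conditions: H2 (1 atm), Pd/C (10%), EtOAc, rt
Reagents that add atoms: none
Why: Heterogeneous hydrogenation of the enone should deliver hydrogen to the α-face, anti to the 7a-methyl, setting C1 with the acyl group β (also the thermodynamically preferred epimer), while the benzyl ester is hydrogenolysed in the same operation.

Step 14
Reactants: 22 2-[(3S,4S)-2-oxo-4-{[(1S,3aS,7aS)-4,4,7a-trimethyloctahydro-1H-inden-1-yl]carbonyl}oxolan-3-yl]acetic acid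
Product: 23 2-[(3S,4R)-2-oxo-4-{1-[(1R,3aS,7aS)-4,4,7a-trimethyloctahydro-1H-inden-1-yl]ethenyl}oxolan-3-yl]acetic acid
Conditions: Zn, CH2Br2, TiCl4, THF (pre-formed reagent, excess; the acid consumes one equivalent), CH2Cl2, 0 °C → rt
Reagents that add atoms: dibromomethane, BrCBr
Why: Takai–Lombardo methylenation uses a non-basic zinc–titanium methylene reagent that converts hindered, enolisable ketones without epimerisation at C1 or C9 or β-elimination of the lactone oxygen, and leaves lactones and carboxylates alone.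

Step 15
Reactants: 23 2-[(3S,4R)-2-oxo-4-{1-[(1R,3aS,7aS)-4,4,7a-trimethyloctahydro-1H-inden-1-yl]ethenyl}oxolan-3-yl]acetic acid
Product: 25 (4S)-4-{(2R)-1-hydroxy-3-[(1R,3aS,7aS)-4,4,7a-trimethyloctahydro-1H-inden-1-yl]but-3-en-2-yl}oxolan-2-one, via dihydroxy acid 24 (not isolated)
Conditions: LiN(SiMe3)2 (1.0 equiv), THF, −78 °C; then LiBH4 (2 equiv), 0 °C → rt; then 1 M HCl, rt
Reagents that add atoms: none
Why: LiBH4 reduces the lactone but not the pre-formed lithium carboxylate (and no borane is generated to touch the alkene); on acidification the γ-hydroxy acid should close to the five-membered lactone in preference to the six-membered alternative, leaving the C9 hydroxymethyl group free (chemoselective reduction then lactonisation, no stereocentre touched).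

Step 16
Reactants: 25 (4S)-4-{(2R)-1-hydroxy-3-[(1R,3aS,7aS)-4,4,7a-trimethyloctahydro-1H-inden-1-yl]but-3-en-2-yl}oxolan-2-one
Product: 26 (2R)-2-[(3S)-5-oxooxolan-3-yl]-3-[(1R,3aS,7aS)-4,4,7a-trimethyloctahydro-1H-inden-1-yl]but-3-en-1-yl acetate
Conditions: Ac2O, pyridine, DMAP (cat.), CH2Cl2, 0 °C → rt
Reagents that add atoms: acetic anhydride, CC(=O)OC(C)=O
Why: DMAP-catalysed acetylation of the primary alcohol under mild conditions should give the target without acyl migration.

**Compound list**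

1 | 4-methylpent-4-en-1-ol | CC(=C)CCCO | starting material
2 | 4-methylpent-4-enal | CC(=C)CCC=O | intermediate
3 | (4S)-2,2-dimethyl-1,3-dioxolane-4-carbaldehyde | O=C[C@@H]1COC(C)(C)O1 | starting material
4 | 3-(triphenyl-λ5-phosphanylidene)butan-2-one | CC(=O)C(C)=P(c1ccccc1)(c1ccccc1)c1ccccc1 | starting material
5 | (3E)-4-[(4R)-2,2-dimethyl-1,3-dioxolan-4-yl]-3-methylbut-3-en-2-one | CC(=O)/C(C)=C/[C@@H]1COC(C)(C)O1 | intermediate
6 | trivalent-iron enolate of the conjugate adduct (drawn as the free enolate anion; C3a set, aldehyde still open) | CC([O-])=C(C)[C@@H]([C@@H]1COC(C)(C)O1)C(C)(C)CCC=O | intermediate (not isolated)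
7 | 1-[(1R,2S,6S)-2-[(4R)-2,2-dimethyl-1,3-dioxolan-4-yl]-6-hydroxy-1,3,3-trimethylcyclohexyl]ethan-1-one (7a-methyl axial and anti to 3a-H; acetyl and dioxolanyl trans-diequatorial; OH axial) | CC(=O)[C@]1(C)[C@@H]([C@@H]2COC(C)(C)O2)C(C)(C)CC[C@@H]1O | intermediate
8 | 1-[(1S,6S)-6-[(4R)-2,2-dimethyl-1,3-dioxolan-4-yl]-1,5,5-trimethylcyclohex-2-en-1-yl]ethan-1-one | CC(=O)[C@]1(C)[C@@H]([C@@H]2COC(C)(C)O2)C(C)(C)CC=C1 | intermediate
9 | 1-[(1S,6S)-6-[(1R)-1,2-dihydroxyethyl]-1,5,5-trimethylcyclohex-2-en-1-yl]ethan-1-one | CC(=O)[C@]1(C)[C@@H]([C@@H](O)CO)C(C)(C)CC=C1 | intermediate (not isolated)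
10 | (1S,2S)-2-acetyl-2,6,6-trimethylcyclohex-3-ene-1-carbaldehyde | CC(=O)[C@]1(C)[C@@H](C=O)C(C)(C)CC=C1 | intermediate
11 | (3aS,7aS)-4,4,7a-trimethyl-3a,4,5,7a-tetrahydro-1H-inden-1-one | O=C1C=C[C@H]2C(C)(C)CC=C[C@]12C | intermediate
12 | (3aS,7aS)-4,4,7a-trimethyloctahydro-1H-inden-1-one (trans-fused) | O=C1CC[C@H]2C(C)(C)CCC[C@]12C | intermediate
13 | potassium enolate of 12 | [K+].[O-]C1=CC[C@H]2C(C)(C)CCC[C@]12C | intermediate (not isolated)
14 | (3aS,7aS)-4,4,7a-trimethyl-3a,4,5,6,7,7a-hexahydro-3H-inden-1-yl trifluoromethanesulfonate | O=S(=O)(OC1=CC[C@H]2C(C)(C)CCC[C@]12C)C(F)(F)F | intermediate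
15 | trimethyl[(3aS,7aS)-4,4,7a-trimethyl-3a,4,5,6,7,7a-hexahydro-3H-inden-1-yl]stannane | C[Sn](C)(C)C1=CC[C@H]2C(C)(C)CCC[C@]12C | intermediate
16 | (3S)-5-oxooxolane-3-carboxylic acid [(S)-paraconic acid] | OC(=O)[C@@H]1COC(=O)C1 | starting material
17 | benzyl bromoacetate | O=C(CBr)OCc1ccccc1 | starting material
18 | dilithium (3S)-5-oxido-2,3-dihydrofuran-3-carboxylate | [Li+].[Li+].[O-]C(=O)[C@@H]1COC([O-])=C1 | intermediate (not isolated)
19 | (3S,4S)-4-[2-(benzyloxy)-2-oxoethyl]-5-oxooxolane-3-carboxylic acid (trans) | OC(=O)[C@@H]1COC(=O)[C@H]1CC(=O)OCc1ccccc1 | intermediate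
20 | benzyl 2-[(3S,4S)-4-(carbonochloridoyl)-2-oxooxolan-3-yl]acetate | O=C(Cl)[C@@H]1COC(=O)[C@H]1CC(=O)OCc1ccccc1 | intermediate
21 | benzyl 2-[(3S,4S)-2-oxo-4-{[(3aS,7aS)-4,4,7a-trimethyl-3a,4,5,6,7,7a-hexahydro-3H-inden-1-yl]carbonyl}oxolan-3-yl]acetate | O=C(C1=CC[C@H]2C(C)(C)CCC[C@]12C)[C@@H]1COC(=O)[C@H]1CC(=O)OCc1ccccc1 | intermediate
22 | 2-[(3S,4S)-2-oxo-4-{[(1S,3aS,7aS)-4,4,7a-trimethyloctahydro-1H-inden-1-yl]carbonyl}oxolan-3-yl]acetic acid | O=C([C@H]1CC[C@H]2C(C)(C)CCC[C@]12C)[C@@H]1COC(=O)[C@H]1CC(=O)O | intermediate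
23 | 2-[(3S,4R)-2-oxo-4-{1-[(1R,3aS,7aS)-4,4,7a-trimethyloctahydro-1H-inden-1-yl]ethenyl}oxolan-3-yl]acetic acid | C=C([C@H]1CC[C@H]2C(C)(C)CCC[C@]12C)[C@@H]1COC(=O)[C@H]1CC(=O)O | intermediate
24 | (3S,4R)-3,4-bis(hydroxymethyl)-5-[(1R,3aS,7aS)-4,4,7a-trimethyloctahydro-1H-inden-1-yl]hex-5-enoic acid | C=C([C@H]1CC[C@H]2C(C)(C)CCC[C@]12C)[C@H](CO)[C@@H](CO)CC(=O)O | intermediate (not isolated)
25 | (4S)-4-{(2R)-1-hydroxy-3-[(1R,3aS,7aS)-4,4,7a-trimethyloctahydro-1H-inden-1-yl]but-3-en-2-yl}oxolan-2-one | C=C([C@H]1CC[C@H]2C(C)(C)CCC[C@]12C)[C@H](CO)[C@H]1COC(=O)C1 | intermediate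
26 | (2R)-2-[(3S)-5-oxooxolan-3-yl]-3-[(1R,3aS,7aS)-4,4,7a-trimethyloctahydro-1H-inden-1-yl]but-3-en-1-yl acetate | C=C([C@H]1CC[C@H]2C(C)(C)CCC[C@]12C)[C@H](COC(C)=O)[C@H]1COC(=O)C1 | target

**Step count and risks**

Total step count: 16. Longest linear sequence: 13 steps (steps 2–9 and 12–16).

Steps most likely to fail:

Step 3. The iron enolate may be protonated, or the aldehyde reduced or acetalised by the silane/alcohol medium, before the aldol closure, so that only one of the two bonds forms. The fallback separates the two bond formations; it sets out from 5 and 1 and returns to the route at 12. The same iron-hydride olefin–enone coupling [Fe(acac)3, PhSiH3, EtOH/(CH2OH)2, 60 °C] of 5 with alcohol 1 should give (4R)-4-[(4R)-2,2-dimethyl-1,3-dioxolan-4-yl]-8-hydroxy-3,5,5-trimethyloctan-2-one F1 (C3a set as in step 3, epimers at the carbon next to the ketone). I2/PPh3/imidazole should convert it into (4R)-4-[(4R)-2,2-dimethyl-1,3-dioxolan-4-yl]-8-iodo-3,5,5-trimethyloctan-2-one F2. KOt-Bu in t-BuOH/THF should then close ring B by 6-(enolexo)-exo-tet alkylation through the more substituted enolate (the eight-membered closure from the methyl enolate does not compete, and the same allylic-strain argument places the 7a-methyl anti to 3a-H) to give 1-[(1S,2S)-2-[(4R)-2,2-dimethyl-1,3-dioxolan-4-yl]-1,3,3-trimethylcyclohexyl]ethan-1-one F3, which already lacks the C7 oxygen. H5IO6 should give (1S,2S)-2-acetyl-2,6,6-trimethylcyclohexane-1-carbaldehyde F4, KOH/MeOH should give (3aS,7aS)-4,4,7a-trimethyl-3a,4,5,6,7,7a-hexahydro-1H-inden-1-one F5, and H2 over Pd/C should give 12.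

Step 6. Enolisation of the hindered aldehyde may epimerise C3a before ring closure, or the strained trans-fused enone may drift to its β,γ-isomer by γ-deprotonation under the equilibrating base. The fallback is a directed aldol that never forms the enone; it sets out from 10 and returns at 12. LiN(SiMe3)2 (1.05 equiv, THF, −78 → 0 °C) should deprotonate only the methyl ketone, and the kinetic enolate should close on the aldehyde to give (3aS,7aS)-3-hydroxy-4,4,7a-trimethyl-2,3,3a,4,5,7a-hexahydro-1H-inden-1-one F6 (epimers at C3). 1,1'-Thiocarbonyldiimidazole should give O-[(3aS,7aS)-4,4,7a-trimethyl-1-oxo-2,3,3a,4,5,7a-hexahydro-1H-inden-3-yl] 1H-imidazole-1-carbothioate F7. Bu3SnH/AIBN (Barton–McCombie deoxygenation) should give (3aS,7aS)-4,4,7a-trimethyl-2,3,3a,4,5,7a-hexahydro-1H-inden-1-one F8, and H2 over Pd/C should give 12.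

Step 14. The zinc–titanium methylene reagent may fail to add to the doubly α-branched ketone, or be consumed by the carboxylic acid. The fallback is a two-stage Peterson olefination; it sets out from 22 and returns at 23. Me3SiCH2Li/CeCl3 (THF, −78 °C; the organocerium reagent adds to hindered, enolisable ketones without enolisation and leaves the lactone and the carboxylate alone) should give 2-[(3S,4S)-4-{1-hydroxy-1-[(1S,3aS,7aS)-4,4,7a-trimethyloctahydro-1H-inden-1-yl]-2-(trimethylsilyl)ethyl}-2-oxooxolan-3-yl]acetic acid F9 (epimers at the carbinol carbon), and aqueous HF in MeCN should eliminate the silanol to give 23.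

Further compounds
F1 | step 3 | (4R)-4-[(4R)-2,2-dimethyl-1,3-dioxolan-4-yl]-8-hydroxy-3,5,5-trimethyloctan-2-one | CC(=O)C(C)[C@@H]([C@@H]1COC(C)(C)O1)C(C)(C)CCCO
F2 | step 3 | (4R)-4-[(4R)-2,2-dimethyl-1,3-dioxolan-4-yl]-8-iodo-3,5,5-trimethyloctan-2-one | CC(=O)C(C)[C@@H]([C@@H]1COC(C)(C)O1)C(C)(C)CCCI
F3 | step 3 | 1-[(1S,2S)-2-[(4R)-2,2-dimethyl-1,3-dioxolan-4-yl]-1,3,3-trimethylcyclohexyl]ethan-1-one | CC(=O)[C@]1(C)[C@@H]([C@@H]2COC(C)(C)O2)C(C)(C)CCC1
F4 | step 3 | (1S,2S)-2-acetyl-2,6,6-trimethylcyclohexane-1-carbaldehyde | CC(=O)[C@]1(C)[C@@H](C=O)C(C)(C)CCC1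
F5 | step 3 | (3aS,7aS)-4,4,7a-trimethyl-3a,4,5,6,7,7a-hexahydro-1H-inden-1-one | O=C1C=C[C@H]2C(C)(C)CCC[C@]12C
F6 | step 6 | (3aS,7aS)-3-hydroxy-4,4,7a-trimethyl-2,3,3a,4,5,7a-hexahydro-1H-inden-1-one | O=C1CC(O)[C@H]2C(C)(C)CC=C[C@]12C
F7 | step 6 | O-[(3aS,7aS)-4,4,7a-trimethyl-1-oxo-2,3,3a,4,5,7a-hexahydro-1H-inden-3-yl] 1H-imidazole-1-carbothioate | O=C1CC(OC(=S)n3ccnc3)[C@H]2C(C)(C)CC=C[C@]12C
F8 | step 6 | (3aS,7aS)-4,4,7a-trimethyl-2,3,3a,4,5,7a-hexahydro-1H-inden-1-one | O=C1CC[C@H]2C(C)(C)CC=C[C@]12C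
F9 | step 14 | 2-[(3S,4S)-4-{1-hydroxy-1-[(1S,3aS,7aS)-4,4,7a-trimethyloctahydro-1H-inden-1-yl]-2-(trimethylsilyl)ethyl}-2-oxooxolan-3-yl]acetic acid | C[Si](C)(C)CC(O)([C@H]1CC[C@H]2C(C)(C)CCC[C@]12C)[C@@H]1COC(=O)[C@H]1CC(=O)O
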